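**Assumption:** the (S,S)-bis(oxazoline) ligand named in step 9 is taken to give the (R)-ester; if a model coupling shows the opposite sense, its (R,R)-enantiomer is used and nothing else changes.

## Retrosynthetic overview

1. Target 22 ⇐ one global BCl3 deprotection of 21 (chelated ortho-OMe, two O-iPr, one O-Bn).
2. 21 ⇐ C–C disconnection at the ester carbinol carbon: an α-aroyloxybutyl radical (from acid 14 + butanal 18 via the 1-bromobutyl ester) is joined to terminal olefin 17 by chiral nickel hydride catalysis, so the hindered ester and its (R)-centre form together.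
3. Acid 14 ⇐ formylation/oxidation of 11 ⇐ B-alkyl Suzuki coupling of aryl bromide 4 with olefin 9 ⇐ (R)-2-propyloxirane 6 + hept-6-enyl Grignard (free-carbinol centre from the chiral pool).
4. Bromide 4 and olefin 17 ⇐ resorcinol 1 by O-alkylation and meta-selective iridium C–H borylation.
5. No ring is built: ring A (benzoate) and ring B (resorcinol) both come intact from resorcinol and are only functionalised.

## Route

Step 1
Reactants: 1 resorcinol
Product: 2 resorcinol dimethyl ether (1,3-dimethoxybenzene)
Conditions: MeI (2.5 equiv), K2CO3, DMF, rt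
Reagents that add atoms: iodomethane, CI
Why: Williamson ether synthesis; both phenoxides are O-methylated cleanly, giving the methyl that stays as the 4-OMe of ring A and the one later removed by chelation.

Step 2
Reactants: 2 resorcinol dimethyl ether
Product: 4 aryl bromide 1-bromo-3,5-dimethoxybenzene, via pinacol 3,5-dimethoxyphenylboronate 3 (not isolated)
Conditions: [Ir(OMe)(cod)]2 (0.5 mol%), 4,4'-di-tert-butyl-2,2'-bipyridine (1 mol%), B2pin2 (0.6 equiv), THF, 80 °C; evaporate; CuBr2 (3 equiv), MeOH/H2O 1:1, 80 °C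
Reagents that add atoms: bis(pinacolato)diboron, CC1(C)OB(OC1(C)C)B1OC(C)(C)C(C)(C)O1 (boryl group of 3 only); CuBr2, [Cu+2].[Br-].[Br-] (Br of 4)
Why: Sterically controlled iridium-catalysed C–H borylation reaches only C5, the one C–H without an ortho substituent, and copper-mediated bromodeboronation in the same pot gives the 1,3,5-pattern that electrophilic substitution cannot.

Step 3
Reactants: 5 alkenyl bromide 7-bromohept-1-ene; 6 epoxide (R)-2-propyloxirane
Product: 9 benzyl ether ({[(4R)-dodec-11-en-4-yl]oxy}methyl)benzene, via hept-6-en-1-ylmagnesium bromide 7 (not isolated), via bromomagnesium (4R)-dodec-11-en-4-olate 8 (not isolated)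
Conditions: Mg, THF, rt; CuI (5 mol%), 6, THF, –30 → 0 °C; then BnBr (1.5 equiv), Bu4NI (10 mol%), DMPU, 0 → 60 °C
Reagents that add atoms: magnesium, [Mg] (in 7 and 8 only); benzyl bromide, BrCc1ccccc1 (benzyl group of 9)
Why: Copper-catalysed Grignard opening of the terminal epoxide at its CH2 carbon (SN2) breaks no bond to the purchased stereocentre, which stays (R) because the new chain still outranks propyl, and the magnesium alkoxide is O-benzylated in the same pot (Williamson ether synthesis, activated by DMPU and iodide).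

Step 4
Reactants: 9 benzyl ether; 4 aryl bromide
Product: 11 arene 1-[(9R)-9-(benzyloxy)dodecyl]-3,5-dimethoxybenzene, via B-alkyl-9-BBN adduct 10 (not isolated)
Conditions: 9-BBN (1.2 equiv), THF, 0 °C → rt; then 4, Pd(OAc)2 (3 mol%), SPhos (6 mol%), aq. K3PO4 (3 M), THF, 65 °C
Reagents that add atoms: 9-borabicyclo[3.3.1]nonane, [H]B1C2CCCC1CCC2 (boryl group of 10 only)
Why: Anti-Markovnikov hydroboration of the terminal olefin followed by B-alkyl Suzuki–Miyaura coupling, with the electron-rich biaryl phosphine driving oxidative addition of the electron-rich aryl bromide; the remote stereocentre is untouched.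

Step 5
Reactants: 11 arene
Product: 13 aldehyde 2-[(9R)-9-(benzyloxy)dodecyl]-4,6-dimethoxybenzaldehyde, via aryl iminium chloride 12 (not isolated)
Conditions: POCl3 (1.5 equiv), DMF, 0 → 70 °C; aq. NaOAc
Reagents that add atoms: N,N-dimethylformamide, CN(C)C=O (formyl carbon of 13 and the NMe2 of 12); water, O (carbonyl oxygen of 13); POCl3, O=P(Cl)(Cl)Cl (chloride of 12 only)
Why: Vilsmeier–Haack formylation of a 5-alkylresorcinol dimethyl ether goes ortho to the chain and para to one OMe rather than between the two OMe groups, as it does for orcinol and olivetol dimethyl ethers.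

Step 6
Reactants: 13 aldehyde
Product: 14 acid 2-[(9R)-9-(benzyloxy)dodecyl]-4,6-dimethoxybenzoic acid
Conditions: NaClO2, NaH2PO4, 2-methylbut-2-ene, t-BuOH/H2O, rt
Reagents that add atoms: sodium chlorite, [Na+].[O-]Cl=O (one oxygen)
Why: Pinnick oxidation converts the hindered electron-rich aldehyde to the acid without touching the benzyl ether, while the olefin scavenger removes HOCl and prevents ring chlorination.

Step 7
Reactants: 1 resorcinol
Product: 15 resorcinol diisopropyl ether (1,3-di(propan-2-yloxy)benzene)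
Conditions: 2-bromopropane (3 equiv), K2CO3, DMF, 70 °C
Reagents that add atoms: 2-bromopropane, CC(C)Br
Why: Williamson ether synthesis; isopropyl ethers survive borylation, strong base and the nickel step, and BCl3 later cleaves them in the presence of an aryl methyl ether.

Step 8
Reactants: 15 resorcinol diisopropyl ether; 5 alkenyl bromide 7-bromohept-1-ene
Product: 17 olefin 1-(hept-6-en-1-yl)-3,5-di(propan-2-yloxy)benzene, via pinacol 3,5-di(propan-2-yloxy)phenylboronate 16 (not isolated)
Conditions: [Ir(OMe)(cod)]2 (0.5 mol%), 4,4'-di-tert-butyl-2,2'-bipyridine (1 mol%), B2pin2 (0.6 equiv), THF, 80 °C; evaporate; 5 (1.2 equiv), Pd(OAc)2 (4 mol%), P(t-Bu)2Me·HBF4 (8 mol%), KOt-Bu (3 equiv), tert-amyl alcohol, rt → 40 °C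
Reagents that add atoms: bis(pinacolato)diboron, CC1(C)OB(OC1(C)C)B1OC(C)(C)C(C)(C)O1 (boryl group of 16 only)
Why: The same sterically controlled C–H borylation gives only the 5-boronate, and alkyl Suzuki–Miyaura coupling with the primary bromide works because the bulky electron-rich trialkylphosphine allows oxidative addition to the alkyl bromide and suppresses β-hydride elimination; the olefin is added only after the iridium stage.

Step 9
Reactants: 14 acid; 18 butanal; 17 olefin
Product: 21 protected ester (4R)-11-[3,5-di(propan-2-yloxy)phenyl]undecan-4-yl 2-[(9R)-9-(benzyloxy)dodecyl]-4,6-dimethoxybenzoate, via acyl bromide 19 (not isolated), via 1-bromobutyl ester 20 (not isolated)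
Conditions: (COBr)2 (1.2 equiv), cat. DMF, CH2Cl2, 0 °C → rt, evaporate; 18 (1.05 equiv), CH2Cl2, 0 °C → rt, evaporate; then NiBr2(dme) (10 mol%), 2,2'-(propane-2,2-diyl)bis[(4S)-4-isopropyl-4,5-dihydro-1,3-oxazole] (12 mol%), 17 (1.5 equiv), (EtO)3SiH (2 equiv), K3PO4·H2O (2.5 equiv), Et2O/DMA, rt
Reagents that add atoms: oxalyl bromide, O=C(Br)C(=O)Br (Br of 19 and 20 only; none of its heavy atoms remain in 21)
Why: Proposed new method: nickel hydride (from divalent nickel, silane and phosphate) adds anti-Markovnikov to the terminal olefin of 17 to give a primary alkylnickel, monovalent nickel abstracts bromine from either epimer of 20 to give one planar α-aroyloxybutyl radical, and the chiral alkylnickel captures it and reductively eliminates from trivalent nickel, so the carbinol C–CH2 bond, the hindered ester and the (R)-centre arise together under catalyst control, independent of the remote C9 centre; the closest known reaction type is the nickel-hydride-catalysed enantioconvergent hydroalkylation of olefins with racemic 1-bromoalkyl esters made in situ from an aldehyde and an acyl bromide (four-component coupling), extended here to a di-ortho-substituted electron-rich aroyl bromide, whose twisted carbonyl may lower rate or ee.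

Step 10
Reactants: 21 protected ester
Product: 22 5'-methoxy-integracin B, (4R)-11-(3,5-dihydroxyphenyl)undecan-4-yl 2-hydroxy-6-[(9R)-9-hydroxydodecyl]-4-methoxybenzoate
Conditions: BCl3 (8 equiv), pentamethylbenzene (5 equiv), CH2Cl2, –78 → 0 °C; MeOH, then aq. NaHCO3
Reagents that add atoms: none
Why: Lewis-acid ether cleavage: BCl3 removes the ortho-OMe through a six-membered boron chelate with the ester carbonyl, the two isopropyl aryl ethers and the benzyl ether (benzyl cation trapped by pentamethylbenzene), while the non-chelated para-OMe and the hindered secondary ester are inert at or below 0 °C, and no bond to either stereocentre is broken.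

## Compound list

1 | resorcinol (benzene-1,3-diol) | Oc1cccc(O)c1 | starting material
2 | 1,3-dimethoxybenzene | COc1cccc(OC)c1 | intermediate
3 | 2-(3,5-dimethoxyphenyl)-4,4,5,5-tetramethyl-1,3,2-dioxaborolane | COc1cc(OC)cc(c1)B1OC(C)(C)C(C)(C)O1 | intermediate
4 | 1-bromo-3,5-dimethoxybenzene | COc1cc(Br)cc(OC)c1 | intermediate
5 | 7-bromohept-1-ene | C=CCCCCCBr | starting material
6 | (R)-2-propyloxirane | CCC[C@@H]1CO1 | starting material
7 | hept-6-en-1-ylmagnesium bromide | C=CCCCCC[Mg]Br | intermediate
8 | bromomagnesium (4R)-dodec-11-en-4-olate | CCC[C@@H](O[Mg]Br)CCCCCCC=C | intermediate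
9 | ({[(4R)-dodec-11-en-4-yl]oxy}methyl)benzene | CCC[C@@H](OCc1ccccc1)CCCCCCC=C | intermediate
10 | 9-[(9R)-9-(benzyloxy)dodecyl]-9-borabicyclo[3.3.1]nonane | CCC[C@@H](OCc1ccccc1)CCCCCCCCB1C2CCCC1CCC2 | intermediate
11 | 1-[(9R)-9-(benzyloxy)dodecyl]-3,5-dimethoxybenzene | CCC[C@@H](OCc1ccccc1)CCCCCCCCc1cc(OC)cc(OC)c1 | intermediate
12 | N-({2-[(9R)-9-(benzyloxy)dodecyl]-4,6-dimethoxyphenyl}methylidene)-N-methylmethanaminium chloride | CCC[C@@H](OCc1ccccc1)CCCCCCCCc1cc(OC)cc(OC)c1C=[N+](C)C.[Cl-] | intermediate
13 | 2-[(9R)-9-(benzyloxy)dodecyl]-4,6-dimethoxybenzaldehyde | CCC[C@@H](OCc1ccccc1)CCCCCCCCc1cc(OC)cc(OC)c1C=O | intermediate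
14 | 2-[(9R)-9-(benzyloxy)dodecyl]-4,6-dimethoxybenzoic acid | CCC[C@@H](OCc1ccccc1)CCCCCCCCc1cc(OC)cc(OC)c1C(=O)O | intermediate
15 | 1,3-di(propan-2-yloxy)benzene | CC(C)Oc1cccc(OC(C)C)c1 | intermediate
16 | 2-[3,5-di(propan-2-yloxy)phenyl]-4,4,5,5-tetramethyl-1,3,2-dioxaborolane | CC(C)Oc1cc(OC(C)C)cc(c1)B1OC(C)(C)C(C)(C)O1 | intermediate
17 | 1-(hept-6-en-1-yl)-3,5-di(propan-2-yloxy)benzene | C=CCCCCCc1cc(OC(C)C)cc(OC(C)C)c1 | intermediate
18 | butanal | CCCC=O | starting material
19 | 2-[(9R)-9-(benzyloxy)dodecyl]-4,6-dimethoxybenzoyl bromide | CCC[C@@H](OCc1ccccc1)CCCCCCCCc1cc(OC)cc(OC)c1C(=O)Br | intermediate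
20 | (1RS)-1-bromobutyl 2-[(9R)-9-(benzyloxy)dodecyl]-4,6-dimethoxybenzoate (both epimers at C–Br) | CCC[C@@H](OCc1ccccc1)CCCCCCCCc1cc(OC)cc(OC)c1C(=O)OC(Br)CCC | intermediate
21 | (4R)-11-[3,5-di(propan-2-yloxy)phenyl]undecan-4-yl 2-[(9R)-9-(benzyloxy)dodecyl]-4,6-dimethoxybenzoate | CCC[C@@H](OCc1ccccc1)CCCCCCCCc1cc(OC)cc(OC)c1C(=O)O[C@H](CCC)CCCCCCCc1cc(OC(C)C)cc(OC(C)C)c1 | intermediate
22 | 5'-methoxy-integracin B, (4R)-11-(3,5-dihydroxyphenyl)undecan-4-yl 2-hydroxy-6-[(9R)-9-hydroxydodecyl]-4-methoxybenzoate | CCC[C@@H](O)CCCCCCCCc1cc(OC)cc(O)c1C(=O)O[C@H](CCC)CCCCCCCc1cc(O)cc(O)c1 | target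

## Step count and risks

Total steps: 10. Longest linear sequence: 7 (steps 1, 2, 4, 5, 6, 9, 10).

**Step 9 (most likely to fail).** The di-ortho-substituted aroyl bromide may add slowly to butanal, or the hindered α-aroyloxy radical may couple with low yield or ee. The fallback sets out from 17 and 18 and comes back at 21. Butanal 18 and acetyl bromide (neat, 0 °C) give racemic 1-bromobutyl acetate F1. F1 is coupled with 17 under the nickel hydride conditions of step 9, but with the (R,R)-ligand, to give (4S)-11-[3,5-di(propan-2-yloxy)phenyl]undecan-4-yl acetate F2. K2CO3 in MeOH gives (4S)-11-[3,5-di(propan-2-yloxy)phenyl]undecan-4-ol F3. Mitsunobu esterification of F3 with acid 14 (PPh3, DIAD, toluene, 0 °C → rt) proceeds with inversion to the (R)-ester 21. The radical step then runs with an unhindered acyl group, and the hindered C–O bond is made by carboxylate SN2 displacement, where bulk at the acyl carbon does not matter.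

**Step 10.** Isopropyl ether cleavage may need temperatures at which the secondary ester, the freed secondary alcohol or the para-OMe begin to suffer, or ring B may be C-alkylated. The fallback sets out from 1 and comes back at 22. Resorcinol 1 with MOMCl and i-Pr2NEt gives 1,3-bis(methoxymethoxy)benzene F4. Borylation as in step 8 gives 2-[3,5-bis(methoxymethoxy)phenyl]-4,4,5,5-tetramethyl-1,3,2-dioxaborolane F5 (used without isolation), and alkyl Suzuki coupling with 5 gives 1-(hept-6-en-1-yl)-3,5-bis(methoxymethoxy)benzene F6. The step-9 coupling with 14 and 18 (through 19 and 20) gives (4R)-11-[3,5-bis(methoxymethoxy)phenyl]undecan-4-yl 2-[(9R)-9-(benzyloxy)dodecyl]-4,6-dimethoxybenzoate F7. BCl3 with pentamethylbenzene at –78 °C then cleaves the acetals, the benzyl ether and the chelated ortho-OMe to give 22 without warming.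

**Step 8.** The telescoped borylation/alkyl-bromide Suzuki coupling may stall with the pinacol boronate or isomerise the olefin. The fallback sets out from 15 and comes back at 17, with the coupling polarity reversed. Borylation of 15 to 16 followed by CuBr2 in MeOH/H2O (as in step 2) gives 1-bromo-3,5-di(propan-2-yloxy)benzene F8. Purchased hepta-1,6-diene (C=CCCCC=C, 4 equiv) is mono-hydroborated with 9-BBN to 9-(hept-6-en-1-yl)-9-borabicyclo[3.3.1]nonane F9 (used without isolation). B-alkyl Suzuki coupling of F9 with F8 (Pd(OAc)2, SPhos, aq. K3PO4, THF, 65 °C) gives 17.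

## Further compounds

F1 | step 9 | 1-bromobutyl acetate (racemic) | CCCC(Br)OC(C)=O
F2 | step 9 | (4S)-11-[3,5-di(propan-2-yloxy)phenyl]undecan-4-yl acetate | CC(=O)O[C@@H](CCC)CCCCCCCc1cc(OC(C)C)cc(OC(C)C)c1
F3 | step 9 | (4S)-11-[3,5-di(propan-2-yloxy)phenyl]undecan-4-ol | O[C@@H](CCC)CCCCCCCc1cc(OC(C)C)cc(OC(C)C)c1
F4 | step 10 | 1,3-bis(methoxymethoxy)benzene | COCOc1cccc(OCOC)c1
F5 | step 10 | 2-[3,5-bis(methoxymethoxy)phenyl]-4,4,5,5-tetramethyl-1,3,2-dioxaborolane | COCOc1cc(OCOC)cc(c1)B1OC(C)(C)C(C)(C)O1
F6 | step 10 | 1-(hept-6-en-1-yl)-3,5-bis(methoxymethoxy)benzene | C=CCCCCCc1cc(OCOC)cc(OCOC)c1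
F7 | step 10 | (4R)-11-[3,5-bis(methoxymethoxy)phenyl]undecan-4-yl 2-[(9R)-9-(benzyloxy)dodecyl]-4,6-dimethoxybenzoate | CCC[C@@H](OCc1ccccc1)CCCCCCCCc1cc(OC)cc(OC)c1C(=O)O[C@H](CCC)CCCCCCCc1cc(OCOC)cc(OCOC)c1
F8 | step 8 | 1-bromo-3,5-di(propan-2-yloxy)benzene | CC(C)Oc1cc(Br)cc(OC(C)C)c1
F9 | step 8 | 9-(hept-6-en-1-yl)-9-borabicyclo[3.3.1]nonane | C=CCCCCCB1C2CCCC1CCC2
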